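**Retrosynthetic overview**
1. After ester cleavage, the last cut is the bond between the quaternary carbon C-3 of the cyclohexane and C-2' of the bicyclo[3.2.1]octane. It is made by Giese addition of a tertiary cyclohexyl radical to a bicyclic enone, and each partner reacts on its own open face.
2. Bicycle numbering: C-1' is the CHO-bearing bridgehead, C-4' the ketone, C-5' the second bridgehead, C-6' the methylidene carbon, C-7' the CH2 next to it, C-8' the one-carbon bridge. C-1'–C-8' and C-5'–C-6' are cut together, which opens both rings to an acyclic keto-aldehyde bearing a vinyl ketone and a propargyl group.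
3. Enabling feature: C-1' is the α-carbon of the aldehyde and lies 1,5 to the C-4' ketone along C-1'–C-8'–C-5'–C-4' (Michael retron). C-6', with its exocyclic CH2, sits on C-5' (α to that ketone) and is tied to C-1' through C-7' (Conia-ene retron of a propargyl group). The monocyclic intermediate has a mirror plane, so one chiral catalyst pair sets both bridgeheads.
4. Cyclohexane ring: enantioselective Diels–Alder reaction of dimethyl fumarate with (E)-piperylene, enolate methylation (quaternary C-1), alkene walk, then Markovnikov hydration to the tertiary alcohol that serves as radical precursor.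
5. Ring order: the six-membered and then the five-membered ring of the bicycle form in one operation (step 3). The cyclohexane ring is made separately (step 5), and the fragments are joined in step 10.

Key step: step 3

Assumption: the absolute sense of induction in the two catalytic asymmetric steps (3 and 5) is taken to be selectable through the catalyst antipode, both antipodes being available; the structures drawn are the ones required.

Step 1
Reactants: 1 pent-4-yn-1-ol
Product: 2 pent-4-ynal
Conditions: TEMPO (10 mol %), PhI(OAc)2 (1.1 equiv), CH2Cl2, rt; used as a solution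
Reagents that add atoms: none
Why: Oxoammonium (TEMPO) oxidation of a primary alcohol stops at the aldehyde in the absence of water and leaves the terminal alkyne untouched; no stereocentre is formed.

Step 2
Reactants: 2 pent-4-ynal; 3 1,5-dichloropentan-3-one
Product: 5 5-oxo-2-(prop-2-yn-1-yl)hept-6-enal, via divinyl ketone 4 (not isolated)
Conditions: 3 (3 equiv), Et3N (6.6 equiv), Et2O, 0 °C, filter; then 2 (1 equiv), (S)-diphenylprolinol methyl ether (5 mol %), ethyl 3,4-dihydroxybenzoate (20 mol %), 4 °C
Reagents that add atoms: none
Why: Double E1cB loss of HCl frees the dienone, and an enamine-catalysed Michael addition of the linear aldehyde to one vinyl group should stop at the mono-adduct because the dienone is in excess and the bulky amine does not engage the α-branched product; the new stereocentre is erased in step 3, so its configuration is immaterial.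

Step 3
Reactants: 5 5-oxo-2-(prop-2-yn-1-yl)hept-6-enal
Product: 7 (1R,5R)-6-methylidene-4-oxobicyclo[3.2.1]octane-1-carbaldehyde, via 4-oxo-1-(prop-2-yn-1-yl)cyclohexane-1-carbaldehyde 6 (not isolated)
Conditions: chiral 2-[bis(3,5-dimethylphenyl)methyl]pyrrolidine (20 mol %), AgNTf2 (10 mol %), cinchona-derived aminophosphine ligand (11 mol %), PhCO2H (20 mol %), toluene, 25 → 40 °C
Reagents that add atoms: none
Why: Proposed new method: the pyrrolidine first turns the α-branched aldehyde of 5 into its enamine, whose α-carbon adds to the terminal carbon of the vinyl ketone (6-endo-trig Michael closure of the six-membered ring, i.e. the second half of a known amine-catalysed [5+1] double Michael annulation of divinyl ketones), and hydrolysis gives achiral 6. The same amine then condenses with the ketone of 6, and the enamine carbon attacks the internal carbon of the Ag(I)-bound terminal alkyne anti to silver (5-exo-dig Conia-ene-type closure of the five-membered ring), protodeargentation leaving the exocyclic methylene. The closest known reaction types are the amine/copper(I) Michael–carbocyclisation cascade of propargyl malonates with enones and the silver(I)/chiral amine desymmetrising cycloisomerisation of alkyne-linked cyclohexanones; new here are their union in an intramolecular sense, an aldehyde as Michael donor and an all-carbon tether that gives a bicyclo[3.2.1]octane. Both stereocentres (C-1 and C-5) arise in the second closure: because 6 has a mirror plane, the matched pair of chiral pyrrolidine and chiral phosphine–silver complex chooses between the two enantiotopic α-methylene groups, and the bridge geometry fixes C-5 relative to C-1 since only an axial propargyl group can reach the α-carbon. The step needs C- over N-addition to the enone, 5-exo over 6-endo attack and no migration of the new double bond; these are secured by the reversibility of the aza-Michael addition, by the Markovnikov bias of a terminal alkyne on a three-atom tether, and by the fact that conjugation with the ketone would need a bridgehead double bond.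

Step 4
Reactants: 7 (1R,5R)-6-methylidene-4-oxobicyclo[3.2.1]octane-1-carbaldehyde
Product: 8 (1R,5R)-6-methylidene-4-oxobicyclo[3.2.1]oct-2-ene-1-carbaldehyde
Conditions: IBX (2.5 equiv), DMSO/PhF 1:2, 70 °C
Reagents that add atoms: none
Why: IBX dehydrogenation of a ketone: only the C-3 methylene can enolise (C-5 is a bridgehead and the aldehyde has no α-hydrogen), so the C-2/C-3 enone is the only possible product and both stereocentres stay untouched.

Step 5
Reactants: 9 dimethyl fumarate; 10 (E)-penta-1,3-diene
Product: 11 dimethyl (1S,2S,3S)-3-methylcyclohex-4-ene-1,2-dicarboxylate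
Conditions: proline-derived o-tolyl-oxazaborolidine activated with HNTf2 (15 mol %), 10 (3 equiv), CH2Cl2, −20 °C → rt
Reagents that add atoms: none
Why: Enantioselective Diels–Alder reaction under chiral oxazaborolidinium catalysis: the catalyst binds one ester carbonyl and shields one of the enantiotopic faces of the fumarate, which sets C-1 and C-2 (trans, from the E-alkene), while the endo and "ortho" orientation of the bound ester places the C-3 methyl cis to the C-2 ester (this centre is erased in step 7, so its epimer converges).

Step 6
Reactants: 11 dimethyl (1S,2S,3S)-3-methylcyclohex-4-ene-1,2-dicarboxylate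
Product: 12 dimethyl (1R,2S,3S)-1,3-dimethylcyclohex-4-ene-1,2-dicarboxylate
Conditions: LDA (1.05 equiv), THF, −78 °C; MeI (3 equiv), DMPU, −78 → −20 °C
Reagents that add atoms: iodomethane CI
Why: Kinetic ester enolate alkylation: LDA should remove the C-1 hydrogen, whose enolate is less strained than that at C-2 (flanked by two branched carbons), and MeI enters the exocyclic enolate on the ring face opposite to the vicinal ester and the C-3 methyl group, so that the quaternary centre forms with the two ester groups cis.

Step 7
Reactants: 12 dimethyl (1R,2S,3S)-1,3-dimethylcyclohex-4-ene-1,2-dicarboxylate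
Product: 13 dimethyl (1R,2S)-1,3-dimethylcyclohex-3-ene-1,2-dicarboxylate
Conditions: RuHCl(CO)(PPh3)3 (5 mol %), toluene, 110 °C
Reagents that add atoms: none
Why: Ruthenium hydride alkene isomerisation (insertion/β-hydride elimination walk) should drain the disubstituted alkene isomers into the trisubstituted one, and the walk stops there because C-1 is quaternary on one side and a shift into conjugation on the other side would need a tertiary ruthenium alkyl at C-3; C-1 and C-2 are not touched.

Step 8
Reactants: 13 dimethyl (1R,2S)-1,3-dimethylcyclohex-3-ene-1,2-dicarboxylate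
Product: 14 dimethyl (1R,2R,3R)-3-hydroxy-1,3-dimethylcyclohexane-1,2-dicarboxylate
Conditions: Mn(dpm)3 (10 mol %), PhSiH3 (2.5 equiv), O2 (1 atm), i-PrOH/CH2Cl2, 0 °C → rt
Reagents that add atoms: dioxygen O=O
Why: Mukaiyama hydration: hydrogen-atom transfer from Mn–H to C-4 gives the tertiary C-3 radical (Markovnikov), which is trapped by O2 on the face opposite to the two cis esters, so the hydroxyl stays away from the C-1 ester and cannot lactonise; this centre becomes planar again in step 10.

Step 9
Reactants: 14 dimethyl (1R,2R,3R)-3-hydroxy-1,3-dimethylcyclohexane-1,2-dicarboxylate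
Product: 16 (1R,2R,3R)-2,3-bis(methoxycarbonyl)-1,3-dimethylcyclohexyl 1,3-dioxoisoindolin-2-yl oxalate, via cyclohexyl chlorooxoacetate 15 (not isolated)
Conditions: (COCl)2 (5 equiv), Et2O, 0 °C → rt, evaporate; N-hydroxyphthalimide (1.1 equiv), Et3N (1.2 equiv), CH2Cl2, 0 °C; filtered, concentrated and used crude
Reagents that add atoms: oxalyl chloride O=C(Cl)C(=O)Cl; N-hydroxyphthalimide O=C1c2ccccc2C(=O)N1O
Why: Two-stage mixed oxalate synthesis: the small and very reactive oxalyl chloride acylates even a hindered tertiary alcohol without breaking its C–O bond (retention), and the remaining acid chloride is esterified by N-hydroxyphthalimide to give a redox-active tert-alkyl oxalate.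

Step 10
Reactants: 16 (1R,2R,3R)-2,3-bis(methoxycarbonyl)-1,3-dimethylcyclohexyl 1,3-dioxoisoindolin-2-yl oxalate; 8 (1R,5R)-6-methylidene-4-oxobicyclo[3.2.1]oct-2-ene-1-carbaldehyde
Product: 17 dimethyl (1R,2S,3S)-3-[(1R,2S,5R)-1-formyl-6-methylidene-4-oxobicyclo[3.2.1]octan-2-yl]-1,3-dimethylcyclohexane-1,2-dicarboxylate
Conditions: Ru(bpy)3(PF6)2 (1.5 mol %), diethyl Hantzsch ester (1.5 equiv), i-Pr2NEt·HBF4 (1 equiv), THF/CH2Cl2 1:1, blue LEDs, rt
Reagents that add atoms: none
Why: Photoredox Giese fragment coupling: single-electron reduction of the N-phthalimidoyl oxalate and loss of two CO2 give the nucleophilic tertiary radical, which adds to the enone β-carbon and not to the aldehyde or the unactivated alkene; C-2 of the bicycle is set by approach on the exo face (the side of the one-carbon bridge, away from the two-carbon bridge), and the quaternary C-3 by bonding on the ring face opposite to the axial C-1 ester and the vicinal C-2 ester.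

Step 11
Reactants: 17 dimethyl (1R,2S,3S)-3-[(1R,2S,5R)-1-formyl-6-methylidene-4-oxobicyclo[3.2.1]octan-2-yl]-1,3-dimethylcyclohexane-1,2-dicarboxylate
Product: 18 (1R,2S,3S)-3-[(1R,2S,5R)-1-formyl-6-methylidene-4-oxobicyclo[3.2.1]octan-2-yl]-1,3-dimethylcyclohexane-1,2-dicarboxylic acid
Conditions: n-PrSLi (8 equiv), HMPA, rt; then 1 M HCl to pH 2, 0 °C
Reagents that add atoms: none
Why: Thiolate SN2 dealkylation of methyl esters: the nucleophile attacks the O-methyl carbon, so hindrance at the two carbonyl groups does not matter, the thiolate adds only reversibly to the non-enolisable aldehyde, and no stereocentre is touched (C-5' is a bridgehead and the ester α-hydrogen is far too weakly acidic).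

**Compound list**
1 | pent-4-yn-1-ol | C#CCCCO | starting material
2 | pent-4-ynal | C#CCCC=O | intermediate
3 | 1,5-dichloropentan-3-one | ClCCC(=O)CCCl | starting material
4 | penta-1,4-dien-3-one (divinyl ketone) | C=CC(=O)C=C | intermediate
5 | 5-oxo-2-(prop-2-yn-1-yl)hept-6-enal (configuration at C-2 immaterial) | C#CCC(C=O)CCC(=O)C=C | intermediate
6 | 4-oxo-1-(prop-2-yn-1-yl)cyclohexane-1-carbaldehyde (achiral) | C#CCC1(C=O)CCC(=O)CC1 | intermediate
7 | (1R,5R)-6-methylidene-4-oxobicyclo[3.2.1]octane-1-carbaldehyde | C=C1C[C@]2(C=O)C[C@H]1C(=O)CC2 | intermediate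
8 | (1R,5R)-6-methylidene-4-oxobicyclo[3.2.1]oct-2-ene-1-carbaldehyde | C=C1C[C@]2(C=O)C[C@H]1C(=O)C=C2 | intermediate
9 | dimethyl fumarate | COC(=O)/C=C/C(=O)OC | starting material
10 | (E)-penta-1,3-diene | C/C=C/C=C | starting material
11 | dimethyl (1S,2S,3S)-3-methylcyclohex-4-ene-1,2-dicarboxylate (esters trans, methyl cis to the C-2 ester) | C[C@H]1C=CC[C@H](C(=O)OC)[C@H]1C(=O)OC | intermediate
12 | dimethyl (1R,2S,3S)-1,3-dimethylcyclohex-4-ene-1,2-dicarboxylate (esters cis, C-1 methyl trans to them) | C[C@H]1C=CC[C@@](C)(C(=O)OC)[C@H]1C(=O)OC | intermediate
13 | dimethyl (1R,2S)-1,3-dimethylcyclohex-3-ene-1,2-dicarboxylate | CC1=CCC[C@@](C)(C(=O)OC)[C@H]1C(=O)OC | intermediate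
14 | dimethyl (1R,2R,3R)-3-hydroxy-1,3-dimethylcyclohexane-1,2-dicarboxylate (OH trans to both esters) | O[C@]1(C)CCC[C@@](C)(C(=O)OC)[C@H]1C(=O)OC | intermediate
15 | (1R,2R,3R)-2,3-bis(methoxycarbonyl)-1,3-dimethylcyclohexyl chlorooxoacetate | O=C(Cl)C(=O)O[C@]1(C)CCC[C@@](C)(C(=O)OC)[C@H]1C(=O)OC | intermediate
16 | (1R,2R,3R)-2,3-bis(methoxycarbonyl)-1,3-dimethylcyclohexyl 1,3-dioxoisoindolin-2-yl oxalate | O=C(O[C@]1(C)CCC[C@@](C)(C(=O)OC)[C@H]1C(=O)OC)C(=O)ON1C(=O)c2ccccc2C1=O | intermediate
17 | dimethyl (1R,2S,3S)-3-[(1R,2S,5R)-1-formyl-6-methylidene-4-oxobicyclo[3.2.1]octan-2-yl]-1,3-dimethylcyclohexane-1,2-dicarboxylate | C=C1C[C@]2(C=O)C[C@H]1C(=O)C[C@H]2[C@]1(C)CCC[C@@](C)(C(=O)OC)[C@H]1C(=O)OC | intermediate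
18 | (1R,2S,3S)-3-[(1R,2S,5R)-1-formyl-6-methylidene-4-oxobicyclo[3.2.1]octan-2-yl]-1,3-dimethylcyclohexane-1,2-dicarboxylic acid | C=C1C[C@]2(C=O)C[C@H]1C(=O)C[C@H]2[C@]1(C)CCC[C@@](C)(C(=O)O)[C@H]1C(=O)O | target

Total step count: 11. Longest linear sequence: 7 (steps 5–11); the other branch has 6 steps (1–4, 10, 11).

**Steps most likely to fail**

1. **Step 3.**
   - What may go wrong: enamine formation from the α-branched aldehyde may be slow, so that polymerisation of the vinyl ketone or lasting amine addition to it takes over. The sequence may stall at the monocyclic stage, or the two enantiotopic methylene groups may be poorly told apart.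
   - Fallback (known chemistry; the two bonds are made in two operations): it sets out from 2 and comes back at 7. α-Methylenation of 2 with aqueous formaldehyde under pyrrolidine/propionic acid catalysis should give 2-methylidenepent-4-ynal F1. An enantioselective, para-selective Diels–Alder reaction of F1 with 2-(triisopropylsilyloxy)buta-1,3-diene under chiral oxazaborolidinium catalysis should give (1R)-1-(prop-2-yn-1-yl)-4-(triisopropylsilyloxy)cyclohex-3-ene-1-carbaldehyde F2. Its regiodefined silyl enol ether should close onto the alkyne under cationic gold(I) catalysis in wet CH2Cl2 (5-exo-dig) to give 7.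

2. **Step 10.**
   - What may go wrong: addition of the tertiary radical to a β-carbon flanked by a quaternary bridgehead may be slow. Premature reduction of the radical, β-elimination of the oxalate before fragmentation, or reduction of the enone could then win, and facial selectivity on either partner may erode.
   - Fallback: it sets out from 13 (with 8) and comes back at 17. Markovnikov addition of HBr to 13 should give dimethyl (1R,2S)-3-bromo-1,3-dimethylcyclohexane-1,2-dicarboxylate F3. A nickel-catalysed reductive conjugate addition (Ni(II)/neocuproine, Mn, Et3SiCl) first turns 8 into a 1-silyloxyallyl-nickel species and makes the C–C bond by reductive elimination at nickel, not by free-radical attack on the hindered carbon. It should give the triethylsilyl enol ether of 17 F4, which dilute acid cleaves to 17.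

3. **Step 7.**
   - What may go wrong: the alkene walk may be incomplete, the double bond may leak into conjugation with the C-2 ester (loss of the C-2 stereocentre), or the catalyst may be deactivated by chelation to the diester.
   - Fallback: it sets out from 12 and comes back at 14. Hydrogenation (H2, Pd/C) should give dimethyl (1R,2S,3S)-1,3-dimethylcyclohexane-1,2-dicarboxylate F5. Hydroxylation of its only unactivated tertiary C–H bond with methyl(trifluoromethyl)dioxirane (O-insertion with retention) should give 14 directly.

**Further compounds**
F1 | step 3 | 2-methylidenepent-4-ynal | C#CCC(=C)C=O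
F2 | step 3 | (1R)-1-(prop-2-yn-1-yl)-4-(triisopropylsilyloxy)cyclohex-3-ene-1-carbaldehyde | C#CC[C@]1(C=O)CC=C(O[Si](C(C)C)(C(C)C)C(C)C)CC1
F3 | step 10 | dimethyl (1R,2S)-3-bromo-1,3-dimethylcyclohexane-1,2-dicarboxylate (C-3 undefined) | CC1(Br)CCC[C@@](C)(C(=O)OC)[C@H]1C(=O)OC
F4 | step 10 | triethylsilyl enol ether of 17 | C=C1C[C@]2(C=O)C[C@H]1C(O[Si](CC)(CC)CC)=C[C@H]2[C@]1(C)CCC[C@@](C)(C(=O)OC)[C@H]1C(=O)OC
F5 | step 7 | dimethyl (1R,2S,3S)-1,3-dimethylcyclohexane-1,2-dicarboxylate | C[C@H]1CCC[C@@](C)(C(=O)OC)[C@H]1C(=O)OC
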